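**Plan**

1. Naming used below: ring A is the methoxy ring; its carbons carry, in ring order, OMe, H, Me, the seven-ring lactone C=O (the A-carbonyl carbon), the diaryl ether O (the A-ether carbon) and CH2OH (the A-hydroxymethyl carbon). Ring B carries, in ring order, the ether O (the B-ether carbon), the seven-ring lactone O (the B-acyloxy carbon), Me, OH (the B-hydroxyl carbon), the γ-lactone C=O (the B-carboxyl carbon) and the lactol carbon (the B-ipso carbon).
2. Retrosynthetic cuts, in order: the three PhCH2–O bonds (one O-benzyl acetal, two BOM ethers); the bond from the B-ipso carbon to the acetal carbon of the γ-lactone ring, back to an aryl bromide with a benzyloxymethyl ester on the neighbouring carboxyl; the C(=O)–O bond of the dioxepinone ring; the diaryl ether bond at the A-ether carbon, giving a ring-A fluoro aldehyde and a ring-B bromophenol.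
3. Forward: rings A (3 steps) and B (4 steps) are made separately and joined by SNAr at the A-ether carbon. The dioxepinone ring is then closed by lactonisation, and the five-membered lactone ring is closed last, on the finished tricycle, by an enantioselective Pd(0) C(sp3)–H arylation.
4. Enabling feature: the B-carboxyl carbon is ortho to the B-ipso carbon, so its O–CH2–OBn ester holds a methylene with two enantiotopic hydrogens where a six-membered aryl–Pd–alkyl palladacycle can form. A bond from the B-ipso carbon to the side chain on the A-hydroxymethyl carbon is excluded, because it would bridge the outer ortho positions of a diaryl ether that the dioxepinone ring already bridges at the inner ones.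
5. Stereochemistry: the single stereocentre (acetal carbon, R) is created in the key step by catalyst-controlled choice between the two hydrogens. It is carried as a configurationally stable O-benzyl acetal and uncovered by neutral hydrogenolysis in the last step.

Key step: step 14

Remark (assumption): the stereocentre is the hemiacetal carbon of a 3-hydroxyphthalide and can epimerise by ring–chain tautomerism in base or protic acid, so it is assumed to hold its configuration only under neutral, aprotic, cold handling; the free OH is therefore released only in the final step.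

**Route**

Step 1
Reactants: 1 1-fluoro-3-methoxy-5-methylbenzene
Product: 2 2-bromo-1-fluoro-5-methoxy-3-methylbenzene
Conditions: NBS, MeCN, 0 °C → rt
Reagents that add atoms: N-bromosuccinimide, O=C1CCC(=O)N1Br
Why: Electrophilic aromatic bromination should go para to the methoxy group, the strongest donor, at the site that is also ortho to F and Me.

Step 2
Reactants: 2 2-bromo-1-fluoro-5-methoxy-3-methylbenzene
Product: 4 tert-butyl 2-fluoro-4-methoxy-6-methylbenzoate, via aryllithium 3 (not isolated)
Conditions: n-BuLi, THF, −78 °C; then Boc2O, −78 °C → rt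
Reagents that add atoms: di-tert-butyl dicarbonate, CC(C)(C)OC(=O)OC(=O)OC(C)(C)C
Why: Bromine–lithium exchange at −78 °C (cold enough to keep the ortho-fluoro aryllithium from losing LiF) followed by acylation with Boc2O, which should stop at the hindered tert-butyl ester.

Step 3
Reactants: 4 tert-butyl 2-fluoro-4-methoxy-6-methylbenzoate
Product: 6 tert-butyl 2-fluoro-3-formyl-4-methoxy-6-methylbenzoate, via arylmagnesium chloride 5 (not isolated)
Conditions: TMPMgCl·LiCl, THF, −20 °C; then DMF; aq. NH4Cl
Reagents that add atoms: N,N-dimethylformamide, CN(C)C=O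
Why: Directed magnesiation with the hindered amide base should take the ring hydrogen flanked by F and OMe (the most acidic C–H; both ortho positions of the ester are blocked and the tert-butyl ester tolerates the base), and DMF formylates the arylmagnesium.

Step 4
Reactants: 7 methyl 2,4-dihydroxy-3-methylbenzoate
Product: 8 methyl 5-formyl-2,4-dihydroxy-3-methylbenzoate
Conditions: Cl2CHOMe, TiCl4, CH2Cl2, 0 °C; then aq. HCl
Reagents that add atoms: dichloromethyl methyl ether, COC(Cl)Cl; water, O
Why: Rieche formylation; position 5 is the only ring position activated by both hydroxyls (ortho to the 4-OH, para to the 2-OH), position 6 being meta to both.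

Step 5
Reactants: 8 methyl 5-formyl-2,4-dihydroxy-3-methylbenzoate
Product: 9 methyl 5-formyl-2,4-bis(methoxymethoxy)-3-methylbenzoate
Conditions: MOMCl, i-Pr2NEt, DMF, 0 → 40 °C
Reagents that add atoms: chloromethyl methyl ether, COCCl
Why: Williamson-type O-alkylation of both chelated phenols with the reactive α-chloro ether; the MOM groups should survive oxidation, bromination and SNAr and fall together with the tert-butyl ester in acid.

Step 6
Reactants: 9 methyl 5-formyl-2,4-bis(methoxymethoxy)-3-methylbenzoate
Product: 11 methyl 5-hydroxy-2,4-bis(methoxymethoxy)-3-methylbenzoate, via aryl formate 10 (not isolated)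
Conditions: mCPBA, NaHCO3, CH2Cl2, rt; then K2CO3 (cat.), MeOH, 0 °C
Reagents that add atoms: 3-chloroperbenzoic acid, O=C(OO)c1cccc(Cl)c1
Why: Baeyer–Villiger (Dakin-type) oxidation, in which the electron-rich aryl group (ortho and para to alkoxy groups) migrates in preference to H, followed by methanolysis of the aryl formate.

Step 7
Reactants: 11 methyl 5-hydroxy-2,4-bis(methoxymethoxy)-3-methylbenzoate
Product: 12 methyl 2-bromo-3-hydroxy-4,6-bis(methoxymethoxy)-5-methylbenzoate
Conditions: NBS, MeCN, 0 °C
Reagents that add atoms: N-bromosuccinimide, O=C1CCC(=O)N1Br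
Why: Electrophilic bromination at the only free ring position, which is ortho to the free phenol.

Step 8
Reactants: 6 tert-butyl 2-fluoro-3-formyl-4-methoxy-6-methylbenzoate; 12 methyl 2-bromo-3-hydroxy-4,6-bis(methoxymethoxy)-5-methylbenzoate
Product: 13 tert-butyl 2-[2-bromo-3-(methoxycarbonyl)-4,6-bis(methoxymethoxy)-5-methylphenoxy]-3-formyl-4-methoxy-6-methylbenzoate
Conditions: K2CO3, DMF, 80 °C
Reagents that add atoms: none
Why: SNAr; the fluoride is flanked by an ortho formyl and an ortho ester group that stabilise the Meisenheimer adduct, and the only free OH of 12 is the nucleophile, so the ether oxygen is fixed on the ring-B carbon between the bromide and a MOM ether.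

Step 9
Reactants: 13 tert-butyl 2-[2-bromo-3-(methoxycarbonyl)-4,6-bis(methoxymethoxy)-5-methylphenoxy]-3-formyl-4-methoxy-6-methylbenzoate
Product: 14 2-[2-bromo-4,6-dihydroxy-3-(methoxycarbonyl)-5-methylphenoxy]-3-formyl-4-methoxy-6-methylbenzoic acid
Conditions: TFA/CH2Cl2/H2O (10:10:1), 0 °C → rt
Reagents that add atoms: none
Why: Acidolysis; the tert-butyl ester fragments to acid and isobutene without attack at the hindered carbonyl and both MOM acetals hydrolyse, while the methyl ester, aldehyde and aryl bromide should be inert.

Step 10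
Reactants: 14 2-[2-bromo-4,6-dihydroxy-3-(methoxycarbonyl)-5-methylphenoxy]-3-formyl-4-methoxy-6-methylbenzoic acid (seco acid)
Product: 15 methyl 6-bromo-4-formyl-8-hydroxy-3-methoxy-1,9-dimethyl-11-oxo-11H-dibenzo[b,e][1,4]dioxepine-7-carboxylate
Conditions: TFAA, toluene, 0 °C → rt; then aq. NaHCO3
Reagents that add atoms: none
Why: TFAA-mediated dehydrative lactonisation, the classical closure for hindered 2-aryloxybenzoic acids; only the hydroxyl ortho to the ether oxygen can reach the activated ring-A acyl group (seven-membered ring), the other hydroxyl being para to the ether oxygen.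

Step 11
Reactants: 15 methyl 6-bromo-4-formyl-8-hydroxy-3-methoxy-1,9-dimethyl-11-oxo-11H-dibenzo[b,e][1,4]dioxepine-7-carboxylate (depsidone aldehyde methyl ester)
Product: 16 6-bromo-4-formyl-8-hydroxy-3-methoxy-1,9-dimethyl-11-oxo-11H-dibenzo[b,e][1,4]dioxepine-7-carboxylic acid
Conditions: LiI, pyridine, 90 °C; then 1 M HCl
Reagents that add atoms: none
Why: Nucleophilic (SN2) demethylation by iodide attacks the ester methyl carbon, a site that neither the aryl lactone nor the aryl methyl ether offers under these conditions.

Step 12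
Reactants: 16 6-bromo-4-formyl-8-hydroxy-3-methoxy-1,9-dimethyl-11-oxo-11H-dibenzo[b,e][1,4]dioxepine-7-carboxylic acid (depsidone aldehyde acid)
Product: 17 6-bromo-8-hydroxy-4-(hydroxymethyl)-3-methoxy-1,9-dimethyl-11-oxo-11H-dibenzo[b,e][1,4]dioxepine-7-carboxylic acid
Conditions: NaBH4, THF/H2O (9:1), 0 °C; then 1 M HCl to pH 2
Reagents that add atoms: none
Why: Chemoselective borohydride reduction of the aryl aldehyde, which should be much faster than attack on the lactone or the carboxylate at low temperature.

Step 13
Reactants: 17 6-bromo-8-hydroxy-4-(hydroxymethyl)-3-methoxy-1,9-dimethyl-11-oxo-11H-dibenzo[b,e][1,4]dioxepine-7-carboxylic acid (depsidone hydroxymethyl acid)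
Product: 18 (benzyloxy)methyl 8-[(benzyloxy)methoxy]-4-{[(benzyloxy)methoxy]methyl}-6-bromo-3-methoxy-1,9-dimethyl-11-oxo-11H-dibenzo[b,e][1,4]dioxepine-7-carboxylate
Conditions: BOMCl (6 equiv), i-Pr2NEt (8 equiv), n-Bu4NI (cat.), CH2Cl2, 40 °C
Reagents that add atoms: benzyl chloromethyl ether, ClCOCc1ccccc1
Why: O-Alkylation of carboxylate, primary alcohol and phenol with the α-chloro ether (iodide-catalysed) installs in one step the O–CH2–O tether for step 14 and two hydrogenolysable protecting groups.

Step 14
Reactants: 18 (benzyloxy)methyl 8-[(benzyloxy)methoxy]-4-{[(benzyloxy)methoxy]methyl}-6-bromo-3-methoxy-1,9-dimethyl-11-oxo-11H-dibenzo[b,e][1,4]dioxepine-7-carboxylate (tris-BOM bromide)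
Product: 19 (1R)-1-(benzyloxy)-4-[(benzyloxy)methoxy]-11-{[(benzyloxy)methoxy]methyl}-10-methoxy-5,8-dimethyl-1H-2,6,12-trioxabenzo[5,6]cyclohepta[1,2-e]indene-3,7-dione (the (R)-O-benzyl acetal of the target, with the phenol and the hydroxymethyl group as BOM ethers)
Conditions: [Pd(π-cinnamyl)Cl]2 (5 mol%), L*·HI (10 mol%; C2-symmetric 1,3-bis[(S)-2,2-dimethyl-1-(1-naphthyl)propyl]imidazolium iodide, or its antipode if the first screen requires it), CsOPiv (0.3 equiv), Cs2CO3 (1.5 equiv), mesitylene, 120 °C
Reagents that add atoms: none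
Why: Proposed new method: Pd(0)L* inserts into the C–Br bond at the B-ipso carbon, pivalate replaces bromide, and a concerted metalation–deprotonation removes one of the two enantiotopic hydrogens of the ester O–CH2–O carbon to give a six-membered aryl–Pd–alkyl palladacycle, from which C(sp2)–C(sp3) reductive elimination forms the aryl–acetal bond; the palladated carbon has only oxygen in its β-positions, so β-hydride elimination is not open. The closest known reaction type is the Pd(0)-catalysed enantioselective intramolecular arylation of methylene C(sp3)–H bonds next to nitrogen or carbon with bulky chiral NHC or phosphine ligands (indolines, indanes, lactams); an O–CH2–O carbon of an acyloxymethyl ether is not an established substrate, but its C–H bonds are more acidic and no more hindered than those. The five-membered lactone ring closes by reductive elimination from the six-membered palladacycle (ring contraction with loss of Pd), which needs the ester in its s-trans rotamer, reachable at 120 °C and locked in the product. The new stereocentre is set in the C–H cleavage step by the chiral ligand, since palladation and reductive elimination both proceed with retention at carbon, and the product is a configurationally stable mixed acetal; the sense of induction cannot be predicted for this substrate class, so the ligand antipode that gives (R) must be fixed by a first screen. Site selectivity is secured by the substrate: only the ester methylene can form a six-membered palladacycle from the B-ipso carbon, the BOM ether on the B-hydroxyl carbon is meta to palladium, and a bond to the methylene on the A-hydroxymethyl carbon would have to bridge the outer ortho positions of a diaryl ether that the dioxepinone ring already bridges at the inner ones.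

Step 15
Reactants: 19 (1R)-1-(benzyloxy)-4-[(benzyloxy)methoxy]-11-{[(benzyloxy)methoxy]methyl}-10-methoxy-5,8-dimethyl-1H-2,6,12-trioxabenzo[5,6]cyclohepta[1,2-e]indene-3,7-dione ((R)-O-benzyl acetal)
Product: 21 (1R)-1,4-dihydroxy-11-(hydroxymethyl)-10-methoxy-5,8-dimethyl-1H-2,6,12-trioxabenzo[5,6]cyclohepta[1,2-e]indene-3,7-dione (target), via bis(hemiformal) 20 (not isolated)
Conditions: H2 (1 atm), 5% Pd/C, EtOAc, 0 °C → rt; filter, concentrate cold
Reagents that add atoms: none
Why: Hydrogenolysis of the three PhCH2–O bonds under neutral conditions, after which the two hemiformals lose formaldehyde; no bond at the acetal carbon is broken, so the (R) configuration from step 14 should be carried over.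

**Compound list**

1 | 1-fluoro-3-methoxy-5-methylbenzene | COc1cc(C)cc(F)c1 | starting material
2 | 2-bromo-1-fluoro-5-methoxy-3-methylbenzene | COc1cc(C)c(Br)c(F)c1 | intermediate
3 | (2-fluoro-4-methoxy-6-methylphenyl)lithium | COc1cc(C)c([Li])c(F)c1 | intermediate (not isolated)
4 | tert-butyl 2-fluoro-4-methoxy-6-methylbenzoate | COc1cc(C)c(C(=O)OC(C)(C)C)c(F)c1 | intermediate
5 | [3-(tert-butoxycarbonyl)-2-fluoro-6-methoxy-4-methylphenyl]magnesium chloride | COc1cc(C)c(C(=O)OC(C)(C)C)c(F)c1[Mg]Cl | intermediate (not isolated)
6 | tert-butyl 2-fluoro-3-formyl-4-methoxy-6-methylbenzoate | COc1cc(C)c(C(=O)OC(C)(C)C)c(F)c1C=O | intermediate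
7 | methyl 2,4-dihydroxy-3-methylbenzoate | COC(=O)c1ccc(O)c(C)c1O | starting material
8 | methyl 5-formyl-2,4-dihydroxy-3-methylbenzoate | COC(=O)c1cc(C=O)c(O)c(C)c1O | intermediate
9 | methyl 5-formyl-2,4-bis(methoxymethoxy)-3-methylbenzoate | COC(=O)c1cc(C=O)c(OCOC)c(C)c1OCOC | intermediate
10 | methyl 5-(formyloxy)-2,4-bis(methoxymethoxy)-3-methylbenzoate | COC(=O)c1cc(OC=O)c(OCOC)c(C)c1OCOC | intermediate (not isolated)
11 | methyl 5-hydroxy-2,4-bis(methoxymethoxy)-3-methylbenzoate | COC(=O)c1cc(O)c(OCOC)c(C)c1OCOC | intermediate
12 | methyl 2-bromo-3-hydroxy-4,6-bis(methoxymethoxy)-5-methylbenzoate | COC(=O)c1c(Br)c(O)c(OCOC)c(C)c1OCOC | intermediate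
13 | tert-butyl 2-[2-bromo-3-(methoxycarbonyl)-4,6-bis(methoxymethoxy)-5-methylphenoxy]-3-formyl-4-methoxy-6-methylbenzoate | COc1cc(C)c(C(=O)OC(C)(C)C)c(Oc2c(Br)c(C(=O)OC)c(OCOC)c(C)c2OCOC)c1C=O | intermediate
14 | 2-[2-bromo-4,6-dihydroxy-3-(methoxycarbonyl)-5-methylphenoxy]-3-formyl-4-methoxy-6-methylbenzoic acid | COc1cc(C)c(C(=O)O)c(Oc2c(Br)c(C(=O)OC)c(O)c(C)c2O)c1C=O | intermediate
15 | methyl 6-bromo-4-formyl-8-hydroxy-3-methoxy-1,9-dimethyl-11-oxo-11H-dibenzo[b,e][1,4]dioxepine-7-carboxylate | COc1cc(C)c2c(c1C=O)Oc1c(c(C)c(O)c(C(=O)OC)c1Br)OC2=O | intermediate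
16 | 6-bromo-4-formyl-8-hydroxy-3-methoxy-1,9-dimethyl-11-oxo-11H-dibenzo[b,e][1,4]dioxepine-7-carboxylic acid | COc1cc(C)c2c(c1C=O)Oc1c(c(C)c(O)c(C(=O)O)c1Br)OC2=O | intermediate
17 | 6-bromo-8-hydroxy-4-(hydroxymethyl)-3-methoxy-1,9-dimethyl-11-oxo-11H-dibenzo[b,e][1,4]dioxepine-7-carboxylic acid | COc1cc(C)c2c(c1CO)Oc1c(c(C)c(O)c(C(=O)O)c1Br)OC2=O | intermediate
18 | (benzyloxy)methyl 8-[(benzyloxy)methoxy]-4-{[(benzyloxy)methoxy]methyl}-6-bromo-3-methoxy-1,9-dimethyl-11-oxo-11H-dibenzo[b,e][1,4]dioxepine-7-carboxylate | COc1cc(C)c2c(c1COCOCc4ccccc4)Oc1c(c(C)c(OCOCc5ccccc5)c(C(=O)OCOCc6ccccc6)c1Br)OC2=O | intermediate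
19 | (1R)-1-(benzyloxy)-4-[(benzyloxy)methoxy]-11-{[(benzyloxy)methoxy]methyl}-10-methoxy-5,8-dimethyl-1H-2,6,12-trioxabenzo[5,6]cyclohepta[1,2-e]indene-3,7-dione | COc1cc(C)c2c(c1COCOCc4ccccc4)Oc1c(c(C)c(OCOCc5ccccc5)c3c1[C@H](OCc6ccccc6)OC3=O)OC2=O | intermediate
20 | (1R)-1-hydroxy-4-(hydroxymethoxy)-11-[(hydroxymethoxy)methyl]-10-methoxy-5,8-dimethyl-1H-2,6,12-trioxabenzo[5,6]cyclohepta[1,2-e]indene-3,7-dione | COc1cc(C)c2c(c1COCO)Oc1c(c(C)c(OCO)c3c1[C@H](O)OC3=O)OC2=O | intermediate (not isolated)
21 | (1R)-1,4-dihydroxy-11-(hydroxymethyl)-10-methoxy-5,8-dimethyl-1H-2,6,12-trioxabenzo[5,6]cyclohepta[1,2-e]indene-3,7-dione | COc1cc(C)c2c(c1CO)Oc1c(c(C)c(O)c3c1[C@H](O)OC3=O)OC2=O | target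

**Count**

Total steps: 15. Longest linear sequence: 12 steps (compound 7 through steps 4–15 to 21).

**Steps most likely to fail**

Step 14 (proposed new method). Several processes could defeat it: protodebromination may outrun C–H palladation; palladation may occur at the methylene of the ring-A side chain, giving a palladacycle that cannot close; the two enantiotopic hydrogens may be poorly discriminated; or base and pivalate at 120 °C may erode the acyloxymethyl ester or the new acetal centre. The fallback uses known chemistry only. It sets out from 17: Stille coupling with tributyl(vinyl)stannane (Pd(PPh3)4, toluene, 90 °C) should give the vinyl acid F1. Ozonolysis (ozone, CH2Cl2/MeOH, −78 °C; then Me2S) cleaves the alkene, and the ortho-formyl acid closes at once to the racemic lactol F2. The enantiomers are then separated by preparative chromatography on a chiral stationary phase (neutral eluent, low temperature), and the (R)-enantiomer is 21, where the fallback rejoins the route. Here the stereocentre comes from resolution instead of catalyst control.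

Step 15. Hydrogenolysis may not stop at the three PhCH2–O bonds: the benzylic C–O bonds of the ring-A hydroxymethyl group and of the lactol carbon can also be cleaved, and the freed lactol may epimerise on the catalyst. The fallback replaces the reductive unmasking by an oxidative one. It sets out from 17: alkylation with (4-methoxybenzyloxy)methyl chloride (i-Pr2NEt, n-Bu4NI, CH2Cl2, 40 °C) should give the tris(4-methoxybenzyloxymethyl) bromide F3. The conditions of step 14 should then close it to the (R)-4-methoxybenzyl acetal F4. DDQ in CH2Cl2/pH 7 buffer at 0 °C removes the three 4-methoxybenzyl groups; the hemiformals lose formaldehyde and 21 results without any reductant.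

Step 11. The demethylation needs heat, and the electron-rich salicylic acid it liberates may decarboxylate, or the aryl lactone may be opened by pyridine or iodide. The fallback moves the ester cleavage in front of the lactonisation. It sets out from 13: LiI in pyridine at 90 °C (no lactone and no free salicylic acid present) should give the ring-B acid F5. TFA/CH2Cl2/H2O then removes the tert-butyl ester and both MOM groups to give the diacid F6. TFAA in toluene lactonises only the ring-A carboxyl onto the hydroxyl ortho to the ether oxygen, the ring-B carboxyl returning as the free acid on aqueous work-up, which gives 16, where the fallback rejoins the route.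

**Further compounds**

F1 | step 14 | 6-ethenyl-8-hydroxy-4-(hydroxymethyl)-3-methoxy-1,9-dimethyl-11-oxo-11H-dibenzo[b,e][1,4]dioxepine-7-carboxylic acid | COc1cc(C)c2c(c1CO)Oc1c(c(C)c(O)c(C(=O)O)c1C=C)OC2=O
F2 | step 14 | racemic 1,4-dihydroxy-11-(hydroxymethyl)-10-methoxy-5,8-dimethyl-1H-2,6,12-trioxabenzo[5,6]cyclohepta[1,2-e]indene-3,7-dione | COc1cc(C)c2c(c1CO)Oc1c(c(C)c(O)c3c1C(O)OC3=O)OC2=O
F3 | step 15 | [(4-methoxybenzyl)oxy]methyl 6-bromo-3-methoxy-8-{[(4-methoxybenzyl)oxy]methoxy}-4-({[(4-methoxybenzyl)oxy]methoxy}methyl)-1,9-dimethyl-11-oxo-11H-dibenzo[b,e][1,4]dioxepine-7-carboxylate | COc1cc(C)c2c(c1COCOCc4ccc(OC)cc4)Oc1c(c(C)c(OCOCc5ccc(OC)cc5)c(C(=O)OCOCc6ccc(OC)cc6)c1Br)OC2=O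
F4 | step 15 | (1R)-10-methoxy-1-[(4-methoxybenzyl)oxy]-4-{[(4-methoxybenzyl)oxy]methoxy}-11-({[(4-methoxybenzyl)oxy]methoxy}methyl)-5,8-dimethyl-1H-2,6,12-trioxabenzo[5,6]cyclohepta[1,2-e]indene-3,7-dione | COc1cc(C)c2c(c1COCOCc4ccc(OC)cc4)Oc1c(c(C)c(OCOCc5ccc(OC)cc5)c3c1[C@H](OCc6ccc(OC)cc6)OC3=O)OC2=O
F5 | step 11 | 2-bromo-3-[2-(tert-butoxycarbonyl)-6-formyl-5-methoxy-3-methylphenoxy]-4,6-bis(methoxymethoxy)-5-methylbenzoic acid | COc1cc(C)c(C(=O)OC(C)(C)C)c(Oc2c(Br)c(C(=O)O)c(OCOC)c(C)c2OCOC)c1C=O
F6 | step 11 | 2-bromo-3-(2-carboxy-6-formyl-5-methoxy-3-methylphenoxy)-4,6-dihydroxy-5-methylbenzoic acid | COc1cc(C)c(C(=O)O)c(Oc2c(Br)c(C(=O)O)c(O)c(C)c2O)c1C=O
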